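Partner is the limiting reagent of this flask: the 19.8 mM charged is less than the 36.0 mM of both substrates together, so open its books first.

left-handed substrate 18 mM; partner 1.10 equiv; protic impurity 5.40 mM; catalyst 0.1 mol%; right-handed substrate 18 mM

    partner + protic impurity → quenched reagent (k1 = 14 M⁻¹ s⁻¹)
    partner + catalyst + right-handed substrate → catalyst + right-handed product (k2 = 64000 M⁻² s⁻¹)
    partner + catalyst + left-handed substrate → catalyst + left-handed product (k3 = 2.0 × 10⁵ M⁻² s⁻¹)
    catalyst + catalyst ⇌ resting dimer (K4 = 34000 M⁻¹, k4 = 24000 M⁻¹ s⁻¹)

- catalyst is single-handed; left-handed substrate and right-handed substrate are mirror images of each other, charged as a racemate, each of them at the stated concentration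
- where a step has two of a species, its rate is k times that concentration squared, and two are used at each turn
- a form made of two catalysts counts as two
- charge of left-handed substrate (flask): 18 mM

- the form that holds most of the catalyst when 20% of the left-handed substrate and right-handed substrate together are converted (catalyst / resting dimer)
- its share of the catalyst then

| Partner ledger | Amount |
|---|---|
| Charged | 19.8 mM |
| Claimed by protic impurity | 5.40 mM |
| Left for both substrates | 14.4 mM |
| Needed at the marked conversion | 7.20 mM |

Read the last two lines together. The substrates' allowance is twice what the mark needs, so the flask can reach the mark even after the impurity has taken its full claim.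

Now keep the catalyst's books the same way. The loading is stated on the left-handed charge, which gives 18.0 µM. The substrate steps hand the catalyst back unchanged, and a resting dimer counts as two, so c(catalyst) plus two c(resting dimer) stays at that total.

At balance, pairing and splitting run equally fast. Divide one rate by the other and time drops out: c(resting dimer) equals 34000 M⁻¹ times c(catalyst) squared. Put this into the books and call the free share s. Two times 34000 M⁻¹ times the total gives a plain number, the load, of 1.22, and the books then say that load times s squared plus s equals one. Solve that quadratic. I get 10.5 µM, the working catalyst: the free catalyst that this balance leaves from the total charged. The books close with 3.75 µM of resting dimer, counted as two.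

The balance relaxes with a time of 0.583 s, and the look comes at 13.5 s. So commit to catalyst, with a share of 58.3%.

The forecast also says catalyst, at 58%, with a range of 46% to 62%. It warns: “The main risk is the basis”.

At 13.5 s, the simulation gives catalyst at 58.3%, with 41.7% as resting dimer.

Take the working catalyst to two of the partner's paths: divide the rate to left-handed product by the rate of quenching, and partner drops out, leaving a ratio of 0.500 from the charged values. At 8.75 s the same ratio stands at 2.0, and by 8.00 s the quench has 80% of its turnover up to 40.0 s behind it.

The constants used here are made up; what happens was integrated by code.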